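**Retrosynthetic overview**

1. The strategy rests on the acyclic quaternary carbinol carbon C3 (bearing CH3 and OH), which sits between two CH2–C(=O) arms that differ only as sinapyl ester (C1) and free acid (C5). The arm C3–C2H2–C1(=O)O is the one-carbon homologue of the C1 carboxyl of (R)-citramalic acid, which already holds the C3 configuration.
2. Last disconnection: fluoride unmasking of three silicon groups (TMSE ester at C5, TES ether on the C3 oxygen, aryl TBS ether).
3. Key disconnection: the C2–C3 bond and the acyl C1–O bond, both made in one silver-catalysed Wolff rearrangement of a citramalate diazoketone, with capture of the ketene by TBS-protected (Z)-sinapyl alcohol.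
4. The diazoketone comes from (R)-citramalic acid (dioxolanone, TMSE ester, hydrolysis, TES ether, diazoketone). The Z-alcohol comes from syringaldehyde (silylation, Still–Gennari olefination, DIBAL-H).
5. Rings: none is built for the skeleton. The benzene ring is bought with syringaldehyde, and the dioxolanone of step 1 is a temporary protecting ring that step 3 opens.

Key step: step 9

Remark 1: (R)-(−)-citramalic acid is taken as the commercial single enantiomer. Its stereocentre is never a reacting centre; the descriptor of 17 reads S only because the silicon-bearing TMSE arm outranks the sinapyl arm in the CIP order.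
Remark 2: all compounds that contain the Z-styrene (14 onward) are to be handled with exclusion of light and acid.

**Route**

Step 1
Reactants: 1 (R)-citramalic acid
Product: 2 (R)-2-(2,2,4-trimethyl-5-oxo-1,3-dioxolan-4-yl)acetic acid
Conditions: 2,2-dimethoxypropane, PPTS (cat.), CH2Cl2, rt
Reagents that add atoms: 2,2-dimethoxypropane, COC(C)(C)OC
Why: Acid-catalysed transketalisation should tie the tertiary hydroxyl and the adjacent C1 carboxyl into the five-membered 1,3-dioxolan-4-one (favoured over the six-membered ring with the distal carboxyl), leaving only the CH2CO2H arm free and the stereocentre untouched.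

Step 2
Reactants: 2 (R)-2-(2,2,4-trimethyl-5-oxo-1,3-dioxolan-4-yl)acetic acid; 3 2-(trimethylsilyl)ethanol
Product: 4 2-(trimethylsilyl)ethyl (R)-2-(2,2,4-trimethyl-5-oxo-1,3-dioxolan-4-yl)acetate
Conditions: DCC, DMAP (cat.), CH2Cl2, 0 °C to rt
Reagents that add atoms: none
Why: Steglich esterification of the only free carboxyl; catalytic DMAP at low temperature should not open the hindered dioxolanone.

Step 3
Reactants: 4 2-(trimethylsilyl)ethyl (R)-2-(2,2,4-trimethyl-5-oxo-1,3-dioxolan-4-yl)acetate
Product: 5 (R)-2-hydroxy-2-methyl-4-oxo-4-[2-(trimethylsilyl)ethoxy]butanoic acid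
Conditions: 1 M HCl (aq)/THF, rt
Reagents that add atoms: water, O
Why: Acid hydrolysis of the acylal-type dioxolanone should release acetone and the alpha-hydroxy acid, while a TMSE ester is stable to dilute aqueous acid at room temperature.

Step 4
Reactants: 5 (R)-2-hydroxy-2-methyl-4-oxo-4-[2-(trimethylsilyl)ethoxy]butanoic acid
Product: 7 (R)-2-methyl-4-oxo-2-(triethylsilyloxy)-4-[2-(trimethylsilyl)ethoxy]butanoic acid, via triethylsilyl ester 6 (not isolated)
Conditions: TESOTf (2.5 equiv), 2,6-lutidine, CH2Cl2, −78 to 0 °C; then MeOH/H2O, K2CO3 (cat.), 0 °C; pH 4 buffer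
Reagents that add atoms: triethylsilyl triflate, CC[Si](CC)(CC)OS(=O)(=O)C(F)(F)F
Why: Silyl triflate silylation should cover both the hindered tertiary hydroxyl and the carboxyl, and the far more labile silyl ester is then solvolysed selectively so that only the TES ether remains.

Step 5
Reactants: 7 (R)-2-methyl-4-oxo-2-(triethylsilyloxy)-4-[2-(trimethylsilyl)ethoxy]butanoic acid; 8 trimethylsilyldiazomethane
Product: 10 2-(trimethylsilyl)ethyl (R)-5-diazo-3-methyl-4-oxo-3-(triethylsilyloxy)pentanoate, via mixed carbonic anhydride 9 (not isolated)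
Conditions: i-BuOCOCl, N-methylmorpholine, THF, −15 °C; then TMSCHN2 (2 equiv), MeCN, 0 °C to rt
Reagents that add atoms: none
Why: Acylation of a diazoalkane by a mixed carbonic anhydride (first stage of the Arndt–Eistert sequence), in which the departing isobutyl carbonate removes the C-silyl group so that the primary diazoketone results; the stereocentre has no alpha-hydrogen and cannot epimerise.

Step 6
Reactants: 11 syringaldehyde
Product: 12 4-(tert-butyldimethylsilyloxy)-3,5-dimethoxybenzaldehyde
Conditions: TBSCl, imidazole, DMF, rt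
Reagents that add atoms: tert-butyldimethylsilyl chloride, CC(C)(C)[Si](C)(C)Cl
Why: Standard imidazole-promoted silylation of a phenol, which masks the acidic OH before the strongly basic olefination and the later ketene capture.

Step 7
Reactants: 12 4-(tert-butyldimethylsilyloxy)-3,5-dimethoxybenzaldehyde; 13 methyl bis(2,2,2-trifluoroethyl)phosphonoacetate
Product: 14 methyl (Z)-3-[4-(tert-butyldimethylsilyloxy)-3,5-dimethoxyphenyl]prop-2-enoate
Conditions: KHMDS, 18-crown-6, THF, −78 °C
Reagents that add atoms: none
Why: Still–Gennari olefination, in which the electron-poor bis(trifluoroethyl) phosphonate with a dissociated potassium counter-ion eliminates from the kinetically formed adduct faster than it equilibrates, which should give mainly the Z-cinnamate.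

Step 8
Reactants: 14 methyl (Z)-3-[4-(tert-butyldimethylsilyloxy)-3,5-dimethoxyphenyl]prop-2-enoate
Product: 15 (Z)-3-[4-(tert-butyldimethylsilyloxy)-3,5-dimethoxyphenyl]prop-2-en-1-ol
Conditions: DIBAL-H (2.5 equiv), CH2Cl2, −78 °C; Rochelle salt work-up
Reagents that add atoms: none
Why: 1,2-Reduction of a conjugated ester by DIBAL-H at low temperature should give the allylic alcohol without touching the alkene geometry or the aryl silyl ether.

Step 9
Reactants: 10 2-(trimethylsilyl)ethyl (R)-5-diazo-3-methyl-4-oxo-3-(triethylsilyloxy)pentanoate; 15 (Z)-3-[4-(tert-butyldimethylsilyloxy)-3,5-dimethoxyphenyl]prop-2-en-1-ol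
Product: 17 1-[(Z)-3-[4-(tert-butyldimethylsilyloxy)-3,5-dimethoxyphenyl]prop-2-en-1-yl] 5-[2-(trimethylsilyl)ethyl] (S)-3-methyl-3-(triethylsilyloxy)pentanedioate, via ketene 16 (not isolated)
Conditions: AgOBz (15 mol %), Et3N (3 equiv), 15 (1.3 equiv), THF, −25 °C to rt, dark
Reagents that add atoms: none
Why: Silver(I) with triethylamine induces loss of N2 from diazoketone 10, and the fully substituted carbon C3 (carrying CH3, OTES and CH2CO2TMSE) shifts in a concerted 1,2-migration from the carbonyl carbon to the former diazo carbon, which creates the C2–C3 bond and ketene 16. The primary allylic hydroxyl of 15 then adds to the ketene carbonyl and the enol tautomerises, which creates the acyl C1–O bond, so that homologation and esterification occur in one operation. The closest known reaction type is the Arndt–Eistert homologation by silver-catalysed Wolff rearrangement of alpha-oxygenated diazoketones with alcohol capture of the ketene. No ring is closed and no stereocentre is created; the existing quaternary centre migrates with retention because the migrating carbon stays bonded throughout the shift. The step needs the ketene to be taken only by the allylic hydroxyl, which is secured because the phenol, the tertiary alcohol and the second carboxyl are all masked (TBS, TES, TMSE) and the medium is dry. It also needs the Z-alkene and the beta-siloxy group to survive, which the dark, acid-free, room-temperature conditions and the poor leaving-group ability of a silyl ether should allow.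

Step 10
Reactants: 17 1-[(Z)-3-[4-(tert-butyldimethylsilyloxy)-3,5-dimethoxyphenyl]prop-2-en-1-yl] 5-[2-(trimethylsilyl)ethyl] (S)-3-methyl-3-(triethylsilyloxy)pentanedioate
Product: 18 (R)-3-hydroxy-5-{[(Z)-3-(4-hydroxy-3,5-dimethoxyphenyl)prop-2-en-1-yl]oxy}-3-methyl-5-oxopentanoic acid
Conditions: TBAF (6 equiv), AcOH (3 equiv), THF, 0 °C to rt, dark; pH 4 phosphate work-up
Reagents that add atoms: none
Why: Fluoride-mediated desilylation cleaves the two Si–O bonds directly and fragments the TMSE ester by beta-elimination to ethene and the carboxylate, while the acetic acid keeps the phenol and the tertiary alcohol protonated, so that neither phenoxide-driven loss of the allylic carboxylate nor retro-aldol cleavage is expected.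

**Compound list**

1 | (R)-citramalic acid | C[C@@](O)(CC(=O)O)C(=O)O | starting material
2 | (R)-2-(2,2,4-trimethyl-5-oxo-1,3-dioxolan-4-yl)acetic acid | CC1(C)O[C@](C)(CC(=O)O)C(=O)O1 | intermediate
3 | 2-(trimethylsilyl)ethanol | C[Si](C)(C)CCO | starting material
4 | 2-(trimethylsilyl)ethyl (R)-2-(2,2,4-trimethyl-5-oxo-1,3-dioxolan-4-yl)acetate | CC1(C)O[C@](C)(CC(=O)OCC[Si](C)(C)C)C(=O)O1 | intermediate
5 | (R)-2-hydroxy-2-methyl-4-oxo-4-[2-(trimethylsilyl)ethoxy]butanoic acid | O=C(O)[C@](C)(O)CC(=O)OCC[Si](C)(C)C | intermediate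
6 | triethylsilyl (R)-2-methyl-4-oxo-2-(triethylsilyloxy)-4-[2-(trimethylsilyl)ethoxy]butanoate | CC[Si](CC)(CC)OC(=O)[C@](C)(O[Si](CC)(CC)CC)CC(=O)OCC[Si](C)(C)C | intermediate
7 | (R)-2-methyl-4-oxo-2-(triethylsilyloxy)-4-[2-(trimethylsilyl)ethoxy]butanoic acid | O=C(O)[C@](C)(O[Si](CC)(CC)CC)CC(=O)OCC[Si](C)(C)C | intermediate
8 | trimethylsilyldiazomethane | C[Si](C)(C)C=[N+]=[N-] | starting material
9 | isobutyl carbonic (R)-2-methyl-4-oxo-2-(triethylsilyloxy)-4-[2-(trimethylsilyl)ethoxy]butanoic anhydride | CC(C)COC(=O)OC(=O)[C@](C)(O[Si](CC)(CC)CC)CC(=O)OCC[Si](C)(C)C | intermediate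
10 | 2-(trimethylsilyl)ethyl (R)-5-diazo-3-methyl-4-oxo-3-(triethylsilyloxy)pentanoate | [N-]=[N+]=CC(=O)[C@](C)(O[Si](CC)(CC)CC)CC(=O)OCC[Si](C)(C)C | intermediate
11 | syringaldehyde | COc1cc(C=O)cc(OC)c1O | starting material
12 | 4-(tert-butyldimethylsilyloxy)-3,5-dimethoxybenzaldehyde | COc1cc(C=O)cc(OC)c1O[Si](C)(C)C(C)(C)C | intermediate
13 | methyl bis(2,2,2-trifluoroethyl)phosphonoacetate | COC(=O)CP(=O)(OCC(F)(F)F)OCC(F)(F)F | starting material
14 | methyl (Z)-3-[4-(tert-butyldimethylsilyloxy)-3,5-dimethoxyphenyl]prop-2-enoate | COC(=O)/C=C\c1cc(OC)c(O[Si](C)(C)C(C)(C)C)c(OC)c1 | intermediate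
15 | (Z)-3-[4-(tert-butyldimethylsilyloxy)-3,5-dimethoxyphenyl]prop-2-en-1-ol | COc1cc(/C=C\CO)cc(OC)c1O[Si](C)(C)C(C)(C)C | intermediate
16 | 2-(trimethylsilyl)ethyl (R)-3-methyl-5-oxo-3-(triethylsilyloxy)pent-4-enoate (ketene) | O=C=C[C@](C)(O[Si](CC)(CC)CC)CC(=O)OCC[Si](C)(C)C | intermediate
17 | 1-[(Z)-3-[4-(tert-butyldimethylsilyloxy)-3,5-dimethoxyphenyl]prop-2-en-1-yl] 5-[2-(trimethylsilyl)ethyl] (S)-3-methyl-3-(triethylsilyloxy)pentanedioate | COc1cc(/C=C\COC(=O)C[C@](C)(O[Si](CC)(CC)CC)CC(=O)OCC[Si](C)(C)C)cc(OC)c1O[Si](C)(C)C(C)(C)C | intermediate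
18 | (R)-3-hydroxy-5-{[(Z)-3-(4-hydroxy-3,5-dimethoxyphenyl)prop-2-en-1-yl]oxy}-3-methyl-5-oxopentanoic acid | COc1cc(/C=C\COC(=O)C[C@](C)(O)CC(=O)O)cc(OC)c1O | target

**Step count**

Total: 10 steps. Longest linear sequence: 7 steps (steps 1–5, 9 and 10).

**Steps most likely to fail**

1. Step 9 (Wolff rearrangement with capture by 15). Silver-induced nitrogen loss and migration may be sluggish at the fully substituted centre, or the near-stoichiometric alcohol may capture the hindered ketene too slowly, so that the ketene is lost to benzoate, traces of water or dimerisation. The fallback separates homologation from esterification; it sets out from 10 and comes back at 17. Diazoketone 10 would be rearranged in THF/water, where water as co-solvent captures the ketene. Because no styrene is present at this stage, irradiation at 365 nm or heating may replace silver if needed. This should give (S)-3-methyl-5-oxo-3-(triethylsilyloxy)-5-[2-(trimethylsilyl)ethoxy]pentanoic acid F1. Carbodiimide esterification of F1 with 15 (DCC, cat. DMAP, CH2Cl2, 0 °C, dark) would then give 17.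

2. Step 10 (global fluoride deprotection). Fragmentation of the TMSE ester needs fluoride that is not fully buffered, and under such conditions the liberated phenoxide may expel the allylic carboxylate or the Z-alkene may isomerise; with more buffer the TMSE cleavage may stall. The fallback replaces the fluoride-labile ester by a reductively cleaved one; it sets out from 2 and comes back at 18.
   - Acid 2 would be esterified with 2,2,2-trichloroethanol (DCC, DMAP) to 2,2,2-trichloroethyl (R)-2-(2,2,4-trimethyl-5-oxo-1,3-dioxolan-4-yl)acetate F3.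
   - The operations of steps 3–5 and 9 would be repeated in this series: hydrolysis to (R)-2-hydroxy-2-methyl-4-oxo-4-(2,2,2-trichloroethoxy)butanoic acid F4; silylation through the triethylsilyl ester F5 to (R)-2-methyl-4-oxo-4-(2,2,2-trichloroethoxy)-2-(triethylsilyloxy)butanoic acid F6; activation as the mixed carbonic anhydride F7 and reaction with 8 to 2,2,2-trichloroethyl (R)-5-diazo-3-methyl-4-oxo-3-(triethylsilyloxy)pentanoate F8; silver-catalysed Wolff rearrangement through the ketene F9 with capture by 15 to the sinapyl 2,2,2-trichloroethyl diester F10.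
   - Zinc dust in THF/aqueous KH2PO4 would remove the trichloroethyl group by reductive fragmentation, giving the silyl-protected sinapyl monoester acid F11.
   - Because no C–Si bond then has to be attacked, fully buffered TBAF/AcOH (1:1) should cleave the aryl TBS ether and the TES ether to 18 without free phenoxide.

3. Step 5 (diazoketone formation). The diazoalkane may attack the carbonate carbonyl of the mixed anhydride instead of the acyl carbonyl, which is shielded by the fully substituted siloxy carbon, and so return the acid. The fallback uses an electrophile with a single acyl site; it sets out from 7 and comes back at 10. Acid 7 would be converted under neutral conditions with 1-chloro-N,N,2-trimethylprop-1-en-1-amine (CH2Cl2, 0 °C) to 2-(trimethylsilyl)ethyl (R)-4-chloro-3-methyl-4-oxo-3-(triethylsilyloxy)butanoate F2. Ethereal diazomethane with triethylamine at 0 °C would then acylate to 10; the acid chloride has no alpha-hydrogen, so the amine cannot form a ketene from it.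

**Further compounds**

F1 | step 9 | (S)-3-methyl-5-oxo-3-(triethylsilyloxy)-5-[2-(trimethylsilyl)ethoxy]pentanoic acid | OC(=O)C[C@](C)(O[Si](CC)(CC)CC)CC(=O)OCC[Si](C)(C)C
F2 | step 5 | 2-(trimethylsilyl)ethyl (R)-4-chloro-3-methyl-4-oxo-3-(triethylsilyloxy)butanoate | O=C(Cl)[C@](C)(O[Si](CC)(CC)CC)CC(=O)OCC[Si](C)(C)C
F3 | step 10 | 2,2,2-trichloroethyl (R)-2-(2,2,4-trimethyl-5-oxo-1,3-dioxolan-4-yl)acetate | CC1(C)O[C@](C)(CC(=O)OCC(Cl)(Cl)Cl)C(=O)O1
F4 | step 10 | (R)-2-hydroxy-2-methyl-4-oxo-4-(2,2,2-trichloroethoxy)butanoic acid | O=C(O)[C@](C)(O)CC(=O)OCC(Cl)(Cl)Cl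
F5 | step 10 | triethylsilyl (R)-2-methyl-4-oxo-4-(2,2,2-trichloroethoxy)-2-(triethylsilyloxy)butanoate | CC[Si](CC)(CC)OC(=O)[C@](C)(O[Si](CC)(CC)CC)CC(=O)OCC(Cl)(Cl)Cl
F6 | step 10 | (R)-2-methyl-4-oxo-4-(2,2,2-trichloroethoxy)-2-(triethylsilyloxy)butanoic acid | O=C(O)[C@](C)(O[Si](CC)(CC)CC)CC(=O)OCC(Cl)(Cl)Cl
F7 | step 10 | isobutyl carbonic (R)-2-methyl-4-oxo-4-(2,2,2-trichloroethoxy)-2-(triethylsilyloxy)butanoic anhydride | CC(C)COC(=O)OC(=O)[C@](C)(O[Si](CC)(CC)CC)CC(=O)OCC(Cl)(Cl)Cl
F8 | step 10 | 2,2,2-trichloroethyl (R)-5-diazo-3-methyl-4-oxo-3-(triethylsilyloxy)pentanoate | [N-]=[N+]=CC(=O)[C@](C)(O[Si](CC)(CC)CC)CC(=O)OCC(Cl)(Cl)Cl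
F9 | step 10 | 2,2,2-trichloroethyl (R)-3-methyl-5-oxo-3-(triethylsilyloxy)pent-4-enoate (ketene) | O=C=C[C@](C)(O[Si](CC)(CC)CC)CC(=O)OCC(Cl)(Cl)Cl
F10 | step 10 | 1-[(Z)-3-[4-(tert-butyldimethylsilyloxy)-3,5-dimethoxyphenyl]prop-2-en-1-yl] 5-(2,2,2-trichloroethyl) (S)-3-methyl-3-(triethylsilyloxy)pentanedioate | COc1cc(/C=C\COC(=O)C[C@](C)(O[Si](CC)(CC)CC)CC(=O)OCC(Cl)(Cl)Cl)cc(OC)c1O[Si](C)(C)C(C)(C)C
F11 | step 10 | (R)-5-{[(Z)-3-[4-(tert-butyldimethylsilyloxy)-3,5-dimethoxyphenyl]prop-2-en-1-yl]oxy}-3-methyl-5-oxo-3-(triethylsilyloxy)pentanoic acid | COc1cc(/C=C\COC(=O)C[C@](C)(O[Si](CC)(CC)CC)CC(=O)O)cc(OC)c1O[Si](C)(C)C(C)(C)C
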